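The bond on which everything rests runs from C6 of the perhydro-1-benzoxepine (ring B) to the first carbon of the ethylene bridge. C6 is α to C7, so with C7 as a ketone it is an enolate carbon. The two bridge carbons and C5 of the hydroazulene (ring C) form an allyl unit once the ring C alkene and the azulene C7 oxygen are stored as a 7-methoxy dienol ether. A palladium-catalysed allylic alkylation joins the lithium enolate of enone 5 (epoxide-opening cascade from geranylacetone) with tertiary vinyl carbonate 19 (enyne metathesis, then (4+3) cycloaddition); it forms the bond and leaves the two carbonyl groups differentiated.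

Key step: step 16

Remark: locants follow 1-benzoxepine (O1 to C9a; rings A and B) and azulene (C1 to C8a; rings C and D) numbering; the geometry of the exocyclic dienol ether alkene in 21 to 25 is left open because step 19 erases it.

Step 1
Reactants: 1 geranylacetone
Product: 2 (5R,6R,9R)-5,6:9,10-diepoxy-6,10-dimethylundecan-2-one
Conditions: 1,2:4,5-di-O-isopropylidene-β-D-erythro-2,3-hexodiulo-2,6-pyranose (Shi ketone from D-fructose, 0.3 equiv), Oxone (KHSO5), K2CO3, Bu4NHSO4, MeCN/CH2(OMe)2/aq. buffer pH 10.5, 0 °C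
Reagents that add atoms: potassium peroxymonosulfate, [K+].[O-]S(=O)(=O)OO
Why: Shi asymmetric epoxidation of both trisubstituted alkenes through the spiro dioxirane transition state should give the R,R epoxide from the E-alkene and the R epoxide from the terminal alkene, which sets C5, C6 and C9.

Step 2
Reactants: 2 (5R,6R,9R)-5,6:9,10-diepoxy-6,10-dimethylundecan-2-one
Product: 3 kinetic tert-butyldimethylsilyl enol ether of 2 (2-silyloxy-1-ene)
Conditions: LDA, TBSCl, HMPA, THF, −78 °C (internal quench)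
Reagents that add atoms: tert-butyldimethylsilyl chloride, CC(C)(C)[Si](C)(C)Cl
Why: Kinetic deprotonation of the methyl ketone at the methyl group with in situ O-silylation should give the terminal enol silane and leave the epoxides untouched at −78 °C; no stereocentre is formed.

Step 3
Reactants: 3 kinetic tert-butyldimethylsilyl enol ether of 2
Product: 4 (3R,5aR,9aR)-3-(tert-butyldimethylsilyloxy)-2,2,5a-trimethyloctahydro-1-benzoxepin-7(2H)-one (rings A/B trans-fused)
Conditions: TBSOTf (0.2 equiv), 2,6-di-tert-butyl-4-methylpyridine, CH2Cl2, −78 °C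
Reagents that add atoms: none
Why: In this epoxide-opening cascade (tandem oxa- and carbacyclisation) the silylated terminal epoxide is opened at its tertiary carbon by the internal epoxide oxygen to close the oxepane, the resulting epoxonium ion is opened with inversion at C5a by the enol silane carbon through a chair to close ring B trans-fused, C3 and C9a keep the epoxide configurations, and the silyl group released from the enol ether carries the chain.

Step 4
Reactants: 4 (3R,5aR,9aR)-3-(tert-butyldimethylsilyloxy)-2,2,5a-trimethyloctahydro-1-benzoxepin-7(2H)-one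
Product: 5 (3R,5aR,9aR)-3-(tert-butyldimethylsilyloxy)-2,2,5a-trimethyl-3,4,5,5a,6,9a-hexahydro-1-benzoxepin-7(2H)-one (C8=C9 enone)
Conditions: IBX (2-iodoxybenzoic acid), DMSO, 70 °C
Reagents that add atoms: none
Why: IBX dehydrogenation of the ketone can only give the C8=C9 enone because C5a is quaternary, and this blocks C8 so that later enolisation must occur at C6.

Step 5
Reactants: 6 geraniol
Product: 7 (2R,3R)-2,3-epoxygeraniol
Conditions: Ti(OiPr)4 (5 mol %), D-(−)-diethyl tartrate (6 mol %), t-BuOOH, 4 Å MS, CH2Cl2, −20 °C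
Reagents that add atoms: tert-butyl hydroperoxide, CC(C)(C)OO
Why: Sharpless asymmetric epoxidation with the D-tartrate should deliver oxygen to the face that gives the 2R,3R epoxy alcohol, which fixes the later tertiary carbinol centre.

Step 6
Reactants: 7 (2R,3R)-2,3-epoxygeraniol
Product: 8 (2R,3S)-3-(chloromethyl)-2-methyl-2-(4-methylpent-3-en-1-yl)oxirane
Conditions: PPh3, CCl4, NaHCO3, reflux
Reagents that add atoms: carbon tetrachloride, ClC(Cl)(Cl)Cl
Why: Appel chlorination replaces the primary hydroxyl without touching either epoxide carbon.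

Step 7
Reactants: 8 (2R,3S)-3-(chloromethyl)-2-methyl-2-(4-methylpent-3-en-1-yl)oxirane
Product: 9 (R)-3,7-dimethyloct-6-en-1-yn-3-ol
Conditions: n-BuLi (3.2 equiv), THF, −40 → 0 °C; aq. NH4Cl
Reagents that add atoms: none
Why: Base-induced fragmentation of the chloromethyl oxirane (α-deprotonation, epoxide opening to the chloroalkenyl alkoxide, then loss of HCl) should give the terminal alkynol with the tertiary C–O bond intact, hence R.

Step 8
Reactants: 9 (R)-3,7-dimethyloct-6-en-1-yn-3-ol
Product: 10 (R)-triethyl[(3,7-dimethyloct-6-en-1-yn-3-yl)oxy]silane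
Conditions: Et3SiOTf, 2,6-lutidine, CH2Cl2, −78 → 0 °C
Reagents that add atoms: triethylsilyl trifluoromethanesulfonate, CC[Si](CC)(CC)OS(=O)(=O)C(F)(F)F
Why: Silyl triflate silylation protects the hindered tertiary alcohol for the Lewis-acidic and oxidative steps that follow.

Step 9
Reactants: 10 (R)-triethyl[(3,7-dimethyloct-6-en-1-yn-3-yl)oxy]silane
Product: 11 (R)-triethyl[(1-methyl-2-vinylcyclopent-2-en-1-yl)oxy]silane
Conditions: (H2IMes)(PCy3)Cl2Ru=CHPh (second-generation Grubbs catalyst, 5 mol %), ethene (1 atm), toluene, 60 °C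
Reagents that add atoms: ethene, C=C
Why: Ring-closing enyne metathesis under ethene should close ring D between the internal alkyne carbon and the prenyl CH, expel 2-methylpropene and cap the former alkyne terminus as a vinyl group, which gives the 1,3-diene.

Step 10
Reactants: 12 2-methylpentan-3-one
Product: 13 2,4-dibromo-2-methylpentan-3-one (racemic)
Conditions: Br2 (2.05 equiv), HBr (cat.), CH2Cl2, 0 °C → rt
Reagents that add atoms: bromine, BrBr
Why: Acid-catalysed α,α′-dibromination through the two enols gives the oxyallyl precursor; its stereocentre is lost in the next step.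

Step 11
Reactants: 11 (R)-triethyl[(1-methyl-2-vinylcyclopent-2-en-1-yl)oxy]silane; 13 2,4-dibromo-2-methylpentan-3-one
Product: 14 (1R,3aR)-1,4,4,6-tetramethyl-1-(triethylsilyloxy)-2,3,3a,4,6,7-hexahydroazulen-5(1H)-one (C8=C8a alkene, H-3a cis to the silyloxy group, C6 epimers)
Conditions: Fe2(CO)9 (1.2 equiv), benzene, 60 °C
Reagents that add atoms: none
Why: The iron-bound oxyallyl cation from 13 should add to the diene in a (4+3) cycloaddition that closes ring C, with the unsubstituted diene terminus bonding to the less substituted oxyallyl carbon (so the CMe2 carbon ends on C3a) and with approach anti to the silyloxy group, which sets C3a.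

Step 12
Reactants: 14 (1R,3aR)-1,4,4,6-tetramethyl-1-(triethylsilyloxy)-2,3,3a,4,6,7-hexahydroazulen-5(1H)-one
Product: 15 (1R,3aR)-1,4,4,6-tetramethyl-1-(triethylsilyloxy)-2,3,3a,4-tetrahydroazulene-5,7(1H,6H)-dione (C8=C8a enone)
Conditions: CrO3, 3,5-dimethylpyrazole, CH2Cl2, −20 °C
Reagents that add atoms: chromium trioxide, O=[Cr](=O)=O
Why: Allylic oxidation with the chromium trioxide–dimethylpyrazole complex should convert the only allylic CH2 (C7) into the enone carbonyl, while the silyl ether keeps the tertiary allylic oxygen from oxidative transposition.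

Step 13
Reactants: 15 (1R,3aR)-1,4,4,6-tetramethyl-1-(triethylsilyloxy)-2,3,3a,4-tetrahydroazulene-5,7(1H,6H)-dione
Product: 16 (1R,3aR)-1-hydroxy-7-methoxy-1,4,4,6-tetramethyl-2,3,3a,4-tetrahydroazulen-5(1H)-one (C6=C7 and C8=C8a alkenes)
Conditions: MeOH, HC(OMe)3, p-TsOH (cat.), rt
Reagents that add atoms: methanol, CO
Why: Acid-catalysed enol etherification of the 2-methyl-1,3-dione should take place at the unhindered C7 carbonyl (the C5 carbonyl sits next to the gem-dimethyl carbon) to give the vinylogous ester, and the same conditions methanolyse the tertiary silyl ether.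

Step 14
Reactants: 16 (1R,3aR)-1-hydroxy-7-methoxy-1,4,4,6-tetramethyl-2,3,3a,4-tetrahydroazulen-5(1H)-one
Product: 17 (1R,3aR,8aR)-1-hydroxy-7-methoxy-1,4,4,6-tetramethyl-2,3,3a,4,8,8a-hexahydroazulen-5(1H)-one (cis-fused; H-3a, H-8a and OH on one face)
Conditions: [Ir(cod)(PCy3)(py)]PF6 (5 mol %), H2 (1 atm), CH2Cl2, rt
Reagents that add atoms: none
Why: Hydroxyl-directed homogeneous hydrogenation should deliver hydrogen to C8a from the face of the allylic C1 hydroxyl, which sets the cis ring fusion, while the tetrasubstituted enol ether alkene is not reduced.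

Step 15
Reactants: 17 (1R,3aR,8aR)-1-hydroxy-7-methoxy-1,4,4,6-tetramethyl-2,3,3a,4,8,8a-hexahydroazulen-5(1H)-one
Product: 19 (1R,3aR,8aR)-7-methoxy-1,4,4,6-tetramethyl-5-vinyl-1,2,3,3a,4,5,8,8a-octahydroazulene-1,5-diyl dimethyl dicarbonate (C5 epimers, used crude), via bromomagnesium dialkoxide 18 (not isolated)
Conditions: CH2=CHMgBr (3 equiv), CeCl3, THF, −78 → 0 °C; then ClCO2Me, −78 → 0 °C
Reagents that add atoms: vinylmagnesium bromide, C=C[Mg]Br; methyl chloroformate, COC(Cl)=O
Why: 1,2-Addition of the vinyl organocerium to the hindered vinylogous ester carbonyl (first half of a Stork–Danheiser sequence) and acylation of both alkoxides give the tertiary allylic carbonate; the C5 configuration is irrelevant because C5 is ionised in step 16.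

Step 16
Reactants: 5 (3R,5aR,9aR)-3-(tert-butyldimethylsilyloxy)-2,2,5a-trimethyl-3,4,5,5a,6,9a-hexahydro-1-benzoxepin-7(2H)-one; 19 bis-carbonate of the 5-vinyl azulenediol
Product: 21 (3R,5aR,9aR)-3-(tert-butyldimethylsilyloxy)-6-{2-[(1R,3aR,8aR)-7-methoxy-1-(methoxycarbonyloxy)-1,4,4,6-tetramethyl-2,3,3a,4,8,8a-hexahydroazulen-5(1H)-ylidene]ethyl}-2,2,5a-trimethyl-3,4,5,5a,6,9a-hexahydro-1-benzoxepin-7(2H)-one (C6 epimers), via lithium enolate 20 (not isolated)
Conditions: LiHMDS, LiCl, THF, −78 °C; then 19, Pd(PPh3)4 (5 mol %), −78 → 0 °C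
Reagents that add atoms: none
Why: Kinetic deprotonation of enone 5 occurs at C6, the only non-vinylic CH2 next to the carbonyl, and gives the cross-conjugated lithium enolate 20; zerovalent palladium ionises the tertiary vinyl carbonate of 19 to a π-allyl complex conjugated with the methoxy enol ether, and the enolate carbon attacks its unsubstituted terminus, which forms the C6–CH2 bond and leaves the right half as a base-stable 7-methoxy dienol ether. The closest known reaction type is the Tsuji–Trost allylic alkylation of preformed ketone lithium enolates with allylic carbonates. No ring is closed. The new stereocentre C6 should form mainly anti to the axial C5a methyl group and is corrected by equilibration in step 17, so the kinetic ratio is not critical. The step needs attack at the primary allyl terminus and not at C5 or C7 of the azulene, which the gem-dimethyl group at C4 and the C6 methyl group secure by shielding the inner positions, and it needs C-alkylation at benzoxepine C6 and not at the γ-position, which enolate formation at −78 °C secures.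

Step 17
Reactants: 21 coupled enone–dienol ether
Product: 23 (3R,5aR,6R,9aR)-3-(tert-butyldimethylsilyloxy)-6-{2-[(1R,3aR,8aR)-1-hydroxy-7-methoxy-1,4,4,6-tetramethyl-2,3,3a,4,8,8a-hexahydroazulen-5(1H)-ylidene]ethyl}-2,2,5a-trimethyloctahydro-1-benzoxepin-7(2H)-one, via ketone epimer mixture 22 (not isolated)
Conditions: Cu(OAc)2 (5 mol %), 1,2-bis(diphenylphosphino)benzene (5 mol %), (EtO)2MeSiH, t-BuOH, toluene, rt; then NaOMe, MeOH, rt
Reagents that add atoms: none
Why: Copper hydride conjugate reduction saturates only the disubstituted enone (the dienol ether is not an acceptor), and methoxide then equilibrates C6 to the equatorial side chain cis to the C5a methyl group (the stable arrangement of 9-alkyl-8-oxo-labdane-type ketones) and removes the tertiary carbonate by transesterification.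

Step 18
Reactants: 23 saturated C7 ketone with equatorial C6 side chain
Product: 24 (3R,5aR,6R,7S,9aR)-3-(tert-butyldimethylsilyloxy)-6-{2-[(1R,3aR,8aR)-1-hydroxy-7-methoxy-1,4,4,6-tetramethyl-2,3,3a,4,8,8a-hexahydroazulen-5(1H)-ylidene]ethyl}-2,2,5a,7-tetramethyldecahydro-1-benzoxepin-7-ol
Conditions: MeMgBr, CeCl3, THF, −78 → 0 °C
Reagents that add atoms: methylmagnesium bromide, C[Mg]Br
Why: Organocerium methyl addition suppresses enolisation, and because axial attack is blocked by the 1,3-diaxial C5a methyl group the methyl enters equatorially and gives the axial 7S alcohol; the masked enone cannot react.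

Step 19
Reactants: 24 tertiary alcohol with silyl ether and methyl dienol ether
Product: 26 (1R,3aR,8aR)-5-{2-[(3R,5aR,6R,7S,9aR)-3,7-dihydroxy-2,2,5a,7-tetramethyldecahydro-1-benzoxepin-6-yl]ethyl}-1-hydroxy-1,4,4,6-tetramethyl-2,3,3a,4,8,8a-hexahydroazulen-7(1H)-one, via desilylated dienol ether 25 (not isolated)
Conditions: Bu4NF, THF, rt; then 1 M HCl, 0 °C → rt
Reagents that add atoms: water, O
Why: Fluoride removes the silyl ether, and mild acid hydrolysis of the 1-methoxy diene (protonation at the exocyclic carbon, then water at C7) gives the conjugated tetrasubstituted enone and completes the Stork–Danheiser transposition.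

Step 20
Reactants: 26 enone triol
Product: 27 3-O-acetate of 26
Conditions: Ac2O, pyridine, DMAP (cat.), CH2Cl2, 0 °C → rt
Reagents that add atoms: acetic anhydride, CC(=O)OC(C)=O
Why: Acylation is selective because the benzoxepine C3 hydroxyl is the only secondary alcohol at this stage and the two tertiary alcohols react far more slowly.

Step 21
Reactants: 27 acetoxy enone
Product: 28 (3R,5aR,6R,7S,9aR)-6-{2-[(1R,3aR,7R,8aR)-1,7-dihydroxy-1,4,4,6-tetramethyl-1,2,3,3a,4,7,8,8a-octahydroazulen-5-yl]ethyl}-7-hydroxy-2,2,5a,7-tetramethyldecahydro-1-benzoxepin-3-yl acetate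
Conditions: (S)-1-methyl-3,3-diphenyltetrahydro-1H,3H-pyrrolo[1,2-c][1,3,2]oxazaborole ((S)-Me-CBS, 0.2 equiv), catecholborane, toluene, −78 °C
Reagents that add atoms: none
Why: Corey–Bakshi–Shibata reduction with the S catalyst, which treats the fully substituted alkenyl side as the large group, should deliver hydride to the face that gives the 7R allylic alcohol under reagent control and leaves the acetate intact.

Compound list
1 | geranylacetone, (E)-6,10-dimethylundeca-5,9-dien-2-one | CC(=O)CC/C=C(\C)CCC=C(C)C | starting material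
2 | (5R,6R,9R)-5,6:9,10-diepoxy-6,10-dimethylundecan-2-one | CC(=O)CC[C@H]1O[C@]1(C)CC[C@H]1OC1(C)C | intermediate
3 | kinetic tert-butyldimethylsilyl enol ether of 2 | C=C(O[Si](C)(C)C(C)(C)C)CC[C@H]1O[C@]1(C)CC[C@H]1OC1(C)C | intermediate
4 | (3R,5aR,9aR)-3-(tert-butyldimethylsilyloxy)-2,2,5a-trimethyloctahydro-1-benzoxepin-7(2H)-one | CC(C)(C)[Si](C)(C)O[C@@H]1CC[C@]2(C)CC(=O)CC[C@H]2OC1(C)C | intermediate
5 | (3R,5aR,9aR)-3-(tert-butyldimethylsilyloxy)-2,2,5a-trimethyl-3,4,5,5a,6,9a-hexahydro-1-benzoxepin-7(2H)-one | CC(C)(C)[Si](C)(C)O[C@@H]1CC[C@]2(C)CC(=O)C=C[C@H]2OC1(C)C | intermediate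
6 | geraniol | CC(C)=CCC/C(C)=C/CO | starting material
7 | (2R,3R)-2,3-epoxygeraniol | OC[C@H]1O[C@]1(C)CCC=C(C)C | intermediate
8 | (2R,3S)-3-(chloromethyl)-2-methyl-2-(4-methylpent-3-en-1-yl)oxirane | ClC[C@H]1O[C@]1(C)CCC=C(C)C | intermediate
9 | (R)-3,7-dimethyloct-6-en-1-yn-3-ol | C#C[C@](C)(O)CCC=C(C)C | intermediate
10 | (R)-triethyl[(3,7-dimethyloct-6-en-1-yn-3-yl)oxy]silane | C#C[C@](C)(O[Si](CC)(CC)CC)CCC=C(C)C | intermediate
11 | (R)-triethyl[(1-methyl-2-vinylcyclopent-2-en-1-yl)oxy]silane | C=CC1=CCC[C@@]1(C)O[Si](CC)(CC)CC | intermediate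
12 | 2-methylpentan-3-one | CCC(=O)C(C)C | starting material
13 | 2,4-dibromo-2-methylpentan-3-one (racemic) | CC(Br)C(=O)C(C)(C)Br | intermediate
14 | (1R,3aR)-1,4,4,6-tetramethyl-1-(triethylsilyloxy)-2,3,3a,4,6,7-hexahydroazulen-5(1H)-one (C6 epimers) | O=C1C(C)CC=C2[C@@H](CC[C@@]2(C)O[Si](CC)(CC)CC)C1(C)C | intermediate
15 | (1R,3aR)-1,4,4,6-tetramethyl-1-(triethylsilyloxy)-2,3,3a,4-tetrahydroazulene-5,7(1H,6H)-dione | O=C1C(C)C(=O)C=C2[C@@H](CC[C@@]2(C)O[Si](CC)(CC)CC)C1(C)C | intermediate
16 | (1R,3aR)-1-hydroxy-7-methoxy-1,4,4,6-tetramethyl-2,3,3a,4-tetrahydroazulen-5(1H)-one | O=C1C(C)=C(OC)C=C2[C@@H](CC[C@@]2(C)O)C1(C)C | intermediate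
17 | (1R,3aR,8aR)-1-hydroxy-7-methoxy-1,4,4,6-tetramethyl-2,3,3a,4,8,8a-hexahydroazulen-5(1H)-one | O=C1C(C)=C(OC)C[C@@H]2[C@@H](CC[C@@]2(C)O)C1(C)C | intermediate
18 | bromomagnesium dialkoxide of the 5-vinyl-1,5-diol (C5 epimers) | C=CC1(O[Mg]Br)C(C)=C(OC)C[C@@H]2[C@@H](CC[C@@]2(C)O[Mg]Br)C1(C)C | intermediate
19 | (1R,3aR,8aR)-7-methoxy-1,4,4,6-tetramethyl-5-vinyl-1,2,3,3a,4,5,8,8a-octahydroazulene-1,5-diyl dimethyl dicarbonate (C5 epimers) | C=CC1(OC(=O)OC)C(C)=C(OC)C[C@@H]2[C@@H](CC[C@@]2(C)OC(=O)OC)C1(C)C | intermediate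
20 | lithium enolate of 5 (C6=C7–OLi, cross-conjugated) | CC(C)(C)[Si](C)(C)O[C@@H]1CC[C@]2(C)C=C(O[Li])C=C[C@H]2OC1(C)C | intermediate
21 | coupled enone with 7-methoxy dienol ether and C1 methyl carbonate (benzoxepine C6 epimers) | CC(C)(C)[Si](C)(C)O[C@@H]1CC[C@]2(C)C(CC=C3C(C)=C(OC)C[C@@H]4[C@@H](CC[C@@]4(C)OC(=O)OC)C3(C)C)C(=O)C=C[C@H]2OC1(C)C | intermediate
22 | 8,9-dihydro derivative of 21 (benzoxepine C6 epimers) | CC(C)(C)[Si](C)(C)O[C@@H]1CC[C@]2(C)C(CC=C3C(C)=C(OC)C[C@@H]4[C@@H](CC[C@@]4(C)OC(=O)OC)C3(C)C)C(=O)CC[C@H]2OC1(C)C | intermediate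
23 | (3R,5aR,6R,9aR)-3-(tert-butyldimethylsilyloxy)-6-{2-[(1R,3aR,8aR)-1-hydroxy-7-methoxy-1,4,4,6-tetramethyl-2,3,3a,4,8,8a-hexahydroazulen-5(1H)-ylidene]ethyl}-2,2,5a-trimethyloctahydro-1-benzoxepin-7(2H)-one | CC(C)(C)[Si](C)(C)O[C@@H]1CC[C@]2(C)[C@@H](CC=C3C(C)=C(OC)C[C@@H]4[C@@H](CC[C@@]4(C)O)C3(C)C)C(=O)CC[C@H]2OC1(C)C | intermediate
24 | (3R,5aR,6R,7S,9aR)-3-(tert-butyldimethylsilyloxy)-6-{2-[(1R,3aR,8aR)-1-hydroxy-7-methoxy-1,4,4,6-tetramethyl-2,3,3a,4,8,8a-hexahydroazulen-5(1H)-ylidene]ethyl}-2,2,5a,7-tetramethyldecahydro-1-benzoxepin-7-ol | CC(C)(C)[Si](C)(C)O[C@@H]1CC[C@]2(C)[C@@H](CC=C3C(C)=C(OC)C[C@@H]4[C@@H](CC[C@@]4(C)O)C3(C)C)[C@@](C)(O)CC[C@H]2OC1(C)C | intermediate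
25 | 3-O-desilyl derivative of 24 (triol with methyl dienol ether) | O[C@@H]1CC[C@]2(C)[C@@H](CC=C3C(C)=C(OC)C[C@@H]4[C@@H](CC[C@@]4(C)O)C3(C)C)[C@@](C)(O)CC[C@H]2OC1(C)C | intermediate
26 | (1R,3aR,8aR)-5-{2-[(3R,5aR,6R,7S,9aR)-3,7-dihydroxy-2,2,5a,7-tetramethyldecahydro-1-benzoxepin-6-yl]ethyl}-1-hydroxy-1,4,4,6-tetramethyl-2,3,3a,4,8,8a-hexahydroazulen-7(1H)-one | O[C@@H]1CC[C@]2(C)[C@@H](CCC3=C(C)C(=O)C[C@@H]4[C@@H](CC[C@@]4(C)O)C3(C)C)[C@@](C)(O)CC[C@H]2OC1(C)C | intermediate
27 | 3-O-acetate of 26 | CC(=O)O[C@@H]1CC[C@]2(C)[C@@H](CCC3=C(C)C(=O)C[C@@H]4[C@@H](CC[C@@]4(C)O)C3(C)C)[C@@](C)(O)CC[C@H]2OC1(C)C | intermediate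
28 | (3R,5aR,6R,7S,9aR)-6-{2-[(1R,3aR,7R,8aR)-1,7-dihydroxy-1,4,4,6-tetramethyl-1,2,3,3a,4,7,8,8a-octahydroazulen-5-yl]ethyl}-7-hydroxy-2,2,5a,7-tetramethyldecahydro-1-benzoxepin-3-yl acetate | CC(=O)O[C@@H]1CC[C@]2(C)[C@@H](CCC3=C(C)[C@H](O)C[C@@H]4[C@@H](CC[C@@]4(C)O)C3(C)C)[C@@](C)(O)CC[C@H]2OC1(C)C | target

Total step count: 21 (4 for the left half, 1 for the oxyallyl precursor, 10 for the right half, the key step, 5 after it). Longest linear sequence: 16 steps (geraniol 6 to 28 through steps 5–9 and 11–21).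

Steps most likely to fail

Step 16. The enolate may equilibrate to the extended dienolate or be lost by proton transfer, and the very labile carbonate may ionise and collapse before it meets the enolate, so that the union stays incomplete. The fallback changes the activation from palladium to Lewis acid and sets out from 5 and 19. Enone 5 is converted with LDA and Me3SiCl into the 7-trimethylsilyloxy diene F1, and F1 and 19 are combined with catalytic Me3SiOTf at −78 °C. The carbonate ionises to the methoxy-pentadienyl cation, which the silyl dienol ether should capture at the terminal carbon in a Mukaiyama-type addition. The route is rejoined at 21.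

Step 11. The (4+3) cycloaddition may give the wrong regioisomer or add to the wrong diene face, and the tertiary allylic silyl ether may be ionised by the iron halide. The fallback builds ring C by ring expansion and not by cycloaddition; it sets out from 10 and replaces steps 9 and 11–14. A Pauson–Khand reaction of 10 (Co2(CO)8, then N-methylmorpholine N-oxide) should give the bicyclo[3.3.0]octenone F2 with the gem-dimethyl carbon next to the ketone. RhCl(PPh3)3-catalysed 1,4-hydrosilylation with Et3SiH gives the cis-fused silyl enol ether F3, which is regiodefined because the other α-carbon is quaternary. A (2+2) cycloaddition with chloro(methyl)ketene (2-chloropropanoyl chloride, Et3N) gives cyclobutanone F4. Zinc in acetic acid removes chlorine and triggers the retro-aldol ring expansion to the 6-methyl-5,7-dione F5. Treatment of F5 with MeOH, HC(OMe)3 and p-TsOH as in step 13 rejoins the route at 17.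

Step 21. Hydride may be delivered to the wrong face if the bias of the cis-fused bicycle opposes the catalyst, which would leave the azulene C7 epimer. The fallback uses substrate control followed by inversion and sets out from 27. Luche reduction (NaBH4, CeCl3, MeOH) gives the allylic alcohol favoured by the substrate; if this is the 7S epimer F6, Mitsunobu inversion with chloroacetic acid (PPh3, diisopropyl azodicarboxylate) gives the 7R chloroacetate F7. Thiourea with NaHCO3 in ethanol removes the chloroacetate without touching the acetate, and the route is rejoined at 28.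

Further compounds
F1 | step 16 | (3R,5aR,9aR)-3-(tert-butyldimethylsilyloxy)-2,2,5a-trimethyl-7-(trimethylsilyloxy)-2,3,4,5,5a,9a-hexahydro-1-benzoxepine | CC(C)(C)[Si](C)(C)O[C@@H]1CC[C@]2(C)C=C(O[Si](C)(C)C)C=C[C@H]2OC1(C)C
F2 | step 11 | (5R,8R)-4,4,8-trimethyl-8-(triethylsilyloxy)bicyclo[3.3.0]oct-1-en-3-one (H-5 cis to the silyloxy group) | O=C1C=C2[C@@H](CC[C@@]2(C)O[Si](CC)(CC)CC)C1(C)C
F3 | step 11 | cis-fused 3-(triethylsilyloxy)-4,4,8-trimethyl-8-(triethylsilyloxy)bicyclo[3.3.0]oct-2-ene (H-1, H-5 and the C8 oxygen on one face) | CC[Si](CC)(CC)OC1=C[C@@H]2[C@@H](CC[C@@]2(C)O[Si](CC)(CC)CC)C1(C)C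
F4 | step 11 | chloro(methyl)cyclobutanone (2+2) adduct of F3 (new centres unassigned) | CC1(Cl)C(=O)C2[C@@H]3[C@@H](CC[C@@]3(C)O[Si](CC)(CC)CC)C(C)(C)C12O[Si](CC)(CC)CC
F5 | step 11 | (1R,3aR,8aR)-1,4,4,6-tetramethyl-1-(triethylsilyloxy)octahydroazulene-5,7-dione (C6 epimers) | O=C1C(C)C(=O)C[C@@H]2[C@@H](CC[C@@]2(C)O[Si](CC)(CC)CC)C1(C)C
F6 | step 21 | azulene C7 epimer (7S) of 28 | CC(=O)O[C@@H]1CC[C@]2(C)[C@@H](CCC3=C(C)[C@@H](O)C[C@@H]4[C@@H](CC[C@@]4(C)O)C3(C)C)[C@@](C)(O)CC[C@H]2OC1(C)C
F7 | step 21 | azulene 7-O-chloroacetate of 28 (7R) | CC(=O)O[C@@H]1CC[C@]2(C)[C@@H](CCC3=C(C)[C@H](OC(=O)CCl)C[C@@H]4[C@@H](CC[C@@]4(C)O)C3(C)C)[C@@](C)(O)CC[C@H]2OC1(C)C
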